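## Structural features

The target is a 5,6-dihydro-2H-pyran-2-one (O1, C2 carbonyl, C3=C4, C5, C6) whose two sp3 ring carbons each carry a side chain: C5 an ester oxygen acylated by (2E,4E,6S)-4,6-dimethyldodeca-2,4-dienoic acid, and C6 an (E)-propenoic acid arm (C7=C8–C9O2H). C5 and C6 are adjacent stereocentres, both S, with the acyloxy group and the arm cis on the ring; the third stereocentre, the methyl-bearing C6' of the acyl chain (S), is remote and independent. A free acid, an unsaturated δ-lactone and a doubly conjugated ester must coexist, so the acid has to travel in a mask that comes off without base or nucleophile. The molecule is fragile towards base: deprotonation at C6 (allylic to C7=C8, α to O1) with loss of the C5 carboxylate would aromatise the ring to a 2-pyranone, and any intermediate with a free hydroxyl next to the dienoate can suffer 1,2-acyl migration. The real difficulty is therefore not the carbon skeleton but telling the two vicinal oxygens apart (O5 acylated, O6 becoming O1 of the lactone) while securing the cis relationship at C5/C6 and the cis geometry of C3=C4. The key step uses the fact that C2–C3=C4 can be carried as a linear propiolate that cannot lactonise, and that C6 with O1 and C7 is a glyceraldehyde unit: adding the propiolate to the acetonide-protected aldehyde forms C4–C5, makes the C5 hydroxyl the only free one and leaves O1 and O7 masked together.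

## Logic of the disconnections

29 ⇒ 28. The O–C(CH3)3 bond of the C9 ester is the only change. A free acid would interfere with ylide and carbodiimide chemistry, and a tert-butyl ester is removed by acid alone. The last step must leave the lactone and the dienoate untouched and must not involve base.

28 ⇒ 26 (through 27). The lactone bond O1–C2 is cut and C3=C4 is taken back to the alkyne. The Z-alkene and the ring then arise in one operation, and the linear alkyne cannot cyclise before O5 is acylated. The gain is an acyclic precursor without alkene geometry. The demand is a syn semihydrogenation that spares the E-enoate and the dienoate, and a lactonisation through O6 that is faster than acyl migration.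

26 ⇒ 23 + 24 (through 25). The C7=C8 bond is cut. C8–C9 arrives as the stabilised ylide 24 that already carries the acid mask, and C7 is the primary carbinol of a terminal diol. The demand is oxidation of the primary hydroxyl beside the secondary one, immediate trapping of 25, and E geometry.

23 ⇒ 22. Only the isopropylidene acetal is added back. It has kept O6 and O7 silent during C–C bond formation and acylation. Its removal must not move the acyl group from O5.

22 ⇒ 8 + 21. The acyl–oxygen bond at O5 is cut. This divides the molecule into two fragments of similar size and separates the remote stereocentre from the ring stereocentres. Because O5 is the only free hydroxyl of 8, no regiochemical question arises. The demand is a mild acylation of a base-sensitive γ-hydroxy ynoate with retention at C5.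

8 ⇒ 6 + 7 (key disconnection). The C4–C5 bond is cut between an alkynyl anion equivalent and an aldehyde. This removes one stereocentre and reduces the ring portion to a chiral-pool aldehyde and a three-carbon ester. Derived atom by atom, the CIP descriptors are consistent: the (4S) centre of 6 becomes C6 (S) of 29, and the new (4S) carbinol of 8 becomes C5 (S). The two centres are syn in the chain and cis on the ring. The demand is anti-Felkin (syn) facial selectivity, which must come from the catalyst. 6 is kept as the acetonide and is used freshly distilled, because its hydrate and oligomers are not substrates.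

6 ⇒ 3 ⇒ 2 ⇒ 1. 6 is C4–C6 of 1. In the forward sense the C2–C3 and C3–C4 bonds of the hexonolactone are cleaved after the enediol has been saturated and the terminal diol masked. The stereocentre is bought, not made. The demand is that no step touches C5 of 1.

21 ⇒ 20 ⇒ 17 + 18 (through 19). The C2'=C3' bond of the dienoate is cut to an enal and a two-carbon ylide, after the ester–acid interchange. The demand is E geometry without isomerising the existing trisubstituted alkene.

17 ⇒ 16 ⇒ 13 + 14 (through 15). The C4'=C5' bond is cut to an α-methyl aldehyde and a three-carbon ylide. The demand is E selectivity and no enolisation of 15.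

13 ⇒ 12 ⇒ 11 ⇒ 9 + 10. The C–CH3 bond at the future C6' and the N-acyl bond are cut. The auxiliary 10 turns a straight-chain acid chloride into the (S)-2-methyl unit. The demand is face-selective enolate methylation.

## Other disconnections considered

Alternative 1: The cut is the ring bond O1–C2, the pyranone being read as an oxidised furan. Forward, the furyl carbinol A1, tert-butyl (2E,4S)-4-(furan-2-yl)-4-hydroxybut-2-enoate, would be treated with N-bromosuccinimide in buffered aqueous THF. Oxidation of the furan, opening to the Z-4-oxo-enal and closure of the carbinol oxygen onto the aldehyde carbon would give the pyranone hemiacetal A2, tert-butyl (2E)-3-[(2S)-6-hydroxy-3-oxo-3,6-dihydro-2H-pyran-2-yl]prop-2-enoate. From A2 the lactol carbon would be oxidised to the lactone carbonyl, the C5 ketone reduced to the cis alcohol (hydride anti to the C6 arm), the alcohol esterified with 21 and the tert-butyl ester cleaved.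
In its favour: the furan supplies C2–C5 as one cheap unit and the ring exists from the key step on. O1 is in the ring and O5 is a ketone, so the two oxygens are differentiated as surely as in the chosen plan (equal on this point). No alkyne has to be semihydrogenated beside other alkenes (better), and the core needs fewer operations than steps 1–4 and 12–16 (better on step count).
Against it here: the only stereocentre, C6, is in A2 α to a ketone and γ to the enoate, so it can enolise. After lactol oxidation, tautomerisation to an aromatic hydroxy-2-pyranone would erase it. C5 then depends on substrate-controlled hydride delivery with 1,4-reduction as competitor. A1 must first be obtained enantioenriched and is an ionisable, doubly activated carbinol. The dienoate goes on last, onto a base-sensitive hydroxy lactone.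
Comparison: mechanistically this plan relays all stereochemistry from a labile centre. The chosen plan takes C6 from the chiral pool, keeps it away from any carbonyl until step 14 and sets C5 under catalyst control. That security is judged to outweigh the shorter sequence.

Alternative 2: The cut is C5–C6. Forward, A3, the 3-chloroprop-1-en-1-yl ester of 21, and the aldehyde A4, tert-butyl (2E)-4-oxobut-2-enoate, would be joined with a chiral [Cr(salen)Cl] catalyst, Mn powder and Me3SiCl. Divalent chromium, regenerated from the trivalent complex by Mn, would insert into the C–Cl bond of A3. The γ-acyloxyallyl chromium species would add to A4 through a closed transition state at its oxygen-bearing carbon, giving A5, tert-butyl (2E,4S,5S)-5-{[(2E,4E,6S)-4,6-dimethyldodeca-2,4-dienoyl]oxy}-4-hydroxyhepta-2,6-dienoate. Acryloylation of the new hydroxyl of A5, ring-closing metathesis onto the vinyl group and acid cleavage would finish.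
In its favour: one catalytic step forms the C5–C6 bond and both stereocentres (better than the chosen plan, which uses the chiral pool plus one catalytic step). The dienoate is already on O5, so no separate esterification and no O5/O6 ambiguity arise (equal to the chosen plan). The step count after 21 is about the same (equal).
Against it here: this reaction type is established for simple acyloxy groups and simple aldehydes, with enantio- and syn-selectivity that are usually only moderate. A3 commits the most valuable fragment, in excess, to the least secure step. A4 is an enal-ester open to reduction, pinacol coupling and conjugate addition under Mn/divalent chromium conditions. A5 has a free hydroxyl next to the dienoate, so the acyl-migration hazard is the same as in the chosen plan (equal). The metathesis must choose the vinyl group over the dienoate and the enoate.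
Comparison: structurally both plans differentiate the oxygens by construction. The chosen plan rests on a more broadly precedented addition and puts the precious acid in only after the stereochemistry is secured.

Alternative 3: The cuts are C3=C4 and C7=C8, both made by olefin metathesis on a C2-symmetric core. Forward, the diol A6, (3S,4S)-hexa-1,5-diene-3,4-diol, would be mono-acylated with 21 and then acryloylated to the mixed diester A7, (3S,4S)-4-(prop-2-enoyloxy)hexa-1,5-dien-3-yl (2E,4E,6S)-4,6-dimethyldodeca-2,4-dienoate. Second-generation Grubbs catalyst would close the acrylate of A7 onto the C5 vinyl group, and the acrylate A8, tert-butyl prop-2-enoate, added to the same flask, would cross-couple at the C6 vinyl group to give A9, the tert-butyl ester of the target (identical with 28). Acid cleavage would follow.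
In its favour: both ring stereocentres come from the chiral pool and no stereocentre is created (better on stereochemical security). The two hydroxyls of A6 are homotopic, so mono-acylation has no regiochemical issue. From A6 only four operations are needed (clearly better on step economy).
Against it here: the acrylate of A7 can close onto either vinyl group, giving the six-membered lactone through the C5 vinyl group or a butenolide through the C6 vinyl group, and nothing in A7 forbids the second mode. The remaining vinyl group is hindered, allylic to the lactone oxygen, and must couple with the electron-poor partner A8, which tends to react sluggishly in such cross-metatheses. The ruthenium carbene can also engage the dienoate. Mono- versus bis-acylation of A6 is statistical, and A6 itself costs several steps.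
Comparison: mechanistically this plan stakes regiochemistry on relative metathesis rates, whereas in the chosen plan every bond-forming event has only one possible site. The chosen plan is longer but unambiguous.

Key step: step 4

Assumption (remark on the chemistry): the Me2Zn/ProPhenol alkynylation is taken to follow the facial sense of the known alkynylations with this ligand, with (R,R)-ProPhenol delivering the nucleophile to the Re face of an aldehyde. Si-face delivery, which the (4S) carbinol of 8 requires, is therefore assigned to (S,S)-ProPhenol. If the sense proved reversed for this α-alkoxy aldehyde, the antipodal ligand would be used with no other change.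

## Route

Step 1
Reactants: 1 L-ascorbic acid
Product: 2 L-gulono-1,4-lactone
Conditions: H2 (3.5 bar), 10% Pd/C, H2O, 50 °C
Reagents that add atoms: none
Why: Heterogeneous hydrogenation adds H2 syn to the enediol C2=C3 from the ring face opposite the C4 side chain, which gives the gulono configuration; C4 and C5 are not touched, so the (S) centre that becomes C6 of the target is carried unchanged.

Step 2
Reactants: 2 L-gulono-1,4-lactone
Product: 3 5,6-O-isopropylidene-L-gulono-1,4-lactone
Conditions: 2-methoxypropene, TsOH·H2O (cat.), DMF, 10 °C → rt
Reagents that add atoms: 2-methoxypropene, COC(C)=C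
Why: Acid-catalysed acetalisation with an enol ether under kinetic conditions takes the unhindered terminal 5,6-diol as a dioxolane and leaves the ring 2,3-diol free for the cleavage that follows.

Step 3
Reactants: 3 5,6-O-isopropylidene-L-gulono-1,4-lactone
Product: 6 (4S)-2,2-dimethyl-1,3-dioxolane-4-carbaldehyde, via glyoxylate ester aldehyde 4 (not isolated), via hydroxy aldehyde 5 (not isolated)
Conditions: NaIO4 (2.1 equiv), H2O, pH 5.5 (NaOH), 0 °C → rt; NaCl, CH2Cl2 extraction; distillation
Reagents that add atoms: none
Why: Glycol cleavage by NaIO4 (Malaprade reaction) cuts C2–C3 to give 4, whose glyoxylate ester hydrolyses in the buffered water to the α-hydroxy aldehyde 5, which is cleaved again at C3–C4; the dioxolane carbon takes no part and keeps its configuration, and pH 5.5 protects the acetonide and the α-centre.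

Step 4
Reactants: 6 (4S)-2,2-dimethyl-1,3-dioxolane-4-carbaldehyde; 7 methyl prop-2-ynoate
Product: 8 methyl (4S)-4-[(4S)-2,2-dimethyl-1,3-dioxolan-4-yl]-4-hydroxybut-2-ynoate
Conditions: (S,S)-ProPhenol [2,6-bis{[(2S)-2-(hydroxydiphenylmethyl)pyrrolidin-1-yl]methyl}-4-methylphenol] (20 mol %), Ph3P=O (40 mol %), Me2Zn (3 equiv), 7 (3 equiv), toluene, 0–4 °C; aq. NH4Cl
Reagents that add atoms: none
Why: Me2Zn deprotonates 7 to a methylzinc alkynylide and, with ProPhenol, assembles a catalyst with two phenoxide-bridged zinc centres, one holding the alkynyl group and the other binding the aldehyde oxygen, so that the alkynyl carbon is passed intramolecularly to the carbonyl carbon (C4–C5 bond); the closest known reaction is the Me2Zn/ProPhenol-catalysed enantioselective addition of alkyl propiolates to aldehydes. No ring is closed. The new stereocentre (C4 of 8, C5 of the target) is set by the ligand: (S,S)-ProPhenol is chosen to deliver the alkynyl group to the Si face of 6, which gives the (4S) carbinol, syn to the dioxolane oxygen, because the dioxolanyl carbon outranks the alkynyl carbon. The existing centre of 6 is not touched, since it does not enolise under these weakly basic, Lewis-acidic conditions and its oxygen is tied into the acetonide. The selectivity needed is diastereofacial and runs against the Felkin–Anh preference of 6 (anti product), so the ligand must dominate; the intrinsic bias of this aldehyde towards alkynylzinc reagents is modest, and any α-chelation of zinc by the dioxolane oxygen in toluene would favour the syn product. Chemoselectivity rests on the much faster transfer of alkynyl than of methyl from zinc and on the inertness of the propiolate ester towards the zinc reagents at 0–4 °C, with Ph3P=O added to break up zinc aggregates. A minor (4R) epimer would be a diastereomer and should be separable by chromatography.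

Step 5
Reactants: 9 octanoyl chloride; 10 (4S)-4-benzyl-1,3-oxazolidin-2-one
Product: 11 (4S)-4-benzyl-3-octanoyl-1,3-oxazolidin-2-one
Conditions: n-BuLi, THF, −78 °C; then 9, −78 → 0 °C
Reagents that add atoms: none
Why: N-Acylation of the lithiated oxazolidinone by the acid chloride (addition–elimination); the auxiliary stereocentre is not involved.

Step 6
Reactants: 11 (4S)-4-benzyl-3-octanoyl-1,3-oxazolidin-2-one
Product: 12 (4S)-4-benzyl-3-[(2S)-2-methyloctanoyl]-1,3-oxazolidin-2-one
Conditions: NaN(SiMe3)2, THF, −78 °C; MeI, −78 °C
Reagents that add atoms: iodomethane, CI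
Why: Auxiliary-controlled enolate alkylation (Evans alkylation): the sodium-chelated Z-enolate is methylated on the face opposite the benzyl group, which for the (4S) auxiliary and an n-hexyl chain gives the (2S)-2-methyloctanoyl unit, the future C6' of the acyl chain.

Step 7
Reactants: 12 (4S)-4-benzyl-3-[(2S)-2-methyloctanoyl]-1,3-oxazolidin-2-one
Product: 13 (2S)-2-methyloctan-1-ol
Conditions: LiBH4, H2O (1.1 equiv), Et2O, 0 °C
Reagents that add atoms: none
Why: LiBH4 reduces the more electrophilic exocyclic imide carbonyl to the primary alcohol and releases the intact auxiliary; the α-centre is not enolised under these hydride conditions.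

Step 8
Reactants: 13 (2S)-2-methyloctan-1-ol; 14 ethyl 2-(triphenylphosphoranylidene)propanoate
Product: 16 ethyl (2E,4S)-2,4-dimethyldec-2-enoate, via (2S)-2-methyloctanal 15 (not isolated)
Conditions: TEMPO (10 mol %), PhI(OAc)2 (1.1 equiv), CH2Cl2, rt; then 14 (1.3 equiv), rt → 40 °C
Reagents that add atoms: none
Why: Oxoammonium (TEMPO) oxidation stops at aldehyde 15, which is olefinated in the same flask by the ester-stabilised ylide (one-pot oxidation–Wittig reaction); reversible oxaphosphetane formation gives the E-trisubstituted enoate, and immediate trapping keeps the α-methyl aldehyde from enolising.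

Step 9
Reactants: 16 ethyl (2E,4S)-2,4-dimethyldec-2-enoate
Product: 17 (2E,4S)-2,4-dimethyldec-2-en-1-ol
Conditions: i-Bu2AlH (2.2 equiv), CH2Cl2, −78 °C; aq. potassium sodium tartrate
Reagents that add atoms: none
Why: Excess i-Bu2AlH reduces the conjugated ester by two 1,2-additions to the allylic alcohol without touching the trisubstituted alkene or the allylic stereocentre.

Step 10
Reactants: 17 (2E,4S)-2,4-dimethyldec-2-en-1-ol; 18 ethyl (triphenylphosphoranylidene)acetate
Product: 20 ethyl (2E,4E,6S)-4,6-dimethyldodeca-2,4-dienoate, via (2E,4S)-2,4-dimethyldec-2-enal 19 (not isolated)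
Conditions: MnO2 (10 equiv), 18 (1.3 equiv), CH2Cl2, rt → 40 °C
Reagents that add atoms: none
Why: MnO2 oxidises only the allylic alcohol to enal 19, which the stabilised ylide converts in situ to the dienoate (tandem oxidation–Wittig reaction); the new disubstituted alkene is E by thermodynamic control and the existing alkene is not isomerised.

Step 11
Reactants: 20 ethyl (2E,4E,6S)-4,6-dimethyldodeca-2,4-dienoate
Product: 21 (2E,4E,6S)-4,6-dimethyldodeca-2,4-dienoic acid
Conditions: LiOH·H2O, THF/MeOH/H2O, rt; aq. HCl to pH 3
Reagents that add atoms: lithium hydroxide, [Li+].[OH-]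
Why: Saponification of the ethyl ester by hydroxide (acyl–oxygen cleavage) followed by acidification; the dienoate is not deconjugated at room temperature and the remote C6 hydrogen is too weakly acidic to epimerise.

Step 12
Reactants: 8 methyl (4S)-4-[(4S)-2,2-dimethyl-1,3-dioxolan-4-yl]-4-hydroxybut-2-ynoate; 21 (2E,4E,6S)-4,6-dimethyldodeca-2,4-dienoic acid
Product: 22 methyl (4S)-4-[(4S)-2,2-dimethyl-1,3-dioxolan-4-yl]-4-{[(2E,4E,6S)-4,6-dimethyldodeca-2,4-dienoyl]oxy}but-2-ynoate
Conditions: EDC·HCl (1.5 equiv), DMAP (0.1 equiv), CH2Cl2, 0 °C → rt
Reagents that add atoms: none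
Why: Carbodiimide esterification with catalytic DMAP (Steglich esterification) acylates the only free hydroxyl of 8 with retention at C5; low temperature and little DMAP limit base-induced isomerisation of the γ-hydroxy ynoate and deconjugation of the activated dienoic acid.

Step 13
Reactants: 22 methyl (4S)-4-[(4S)-2,2-dimethyl-1,3-dioxolan-4-yl]-4-{[(2E,4E,6S)-4,6-dimethyldodeca-2,4-dienoyl]oxy}but-2-ynoate
Product: 23 methyl (4S,5S)-4-{[(2E,4E,6S)-4,6-dimethyldodeca-2,4-dienoyl]oxy}-5,6-dihydroxyhex-2-ynoate
Conditions: AcOH/H2O (4:1), 40 °C; toluene azeotrope; crude used at once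
Reagents that add atoms: none
Why: Acid-catalysed hydrolysis of the terminal isopropylidene acetal; the propargylic ester does not ionise because the ynoate destabilises a cation at C5, and acyl migration is slow in acid with the weakly electrophilic dienoate.

Step 14
Reactants: 23 methyl (4S,5S)-4-{[(2E,4E,6S)-4,6-dimethyldodeca-2,4-dienoyl]oxy}-5,6-dihydroxyhex-2-ynoate; 24 tert-butyl (triphenylphosphoranylidene)acetate
Product: 26 1-tert-butyl 8-methyl (2E,4S,5S)-5-{[(2E,4E,6S)-4,6-dimethyldodeca-2,4-dienoyl]oxy}-4-hydroxyoct-2-en-6-ynedioate, via hydroxy aldehyde 25 (not isolated)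
Conditions: TEMPO (20 mol %), PhI(OAc)2 (1.1 equiv), CH2Cl2, 0 °C → rt; then 24 (1.5 equiv), rt
Reagents that add atoms: none
Why: TEMPO/PhI(OAc)2 oxidises the primary hydroxyl of the terminal diol in preference to the secondary one, and the α-hydroxy aldehyde 25 is intercepted at once by the stabilised ylide (one-pot oxidation–Wittig reaction), which gives the E-enoate in an aprotic solvent; the aldehyde reacts with the ylide far faster than the β-substituted ynoate does.

Step 15
Reactants: 26 1-tert-butyl 8-methyl (2E,4S,5S)-5-{[(2E,4E,6S)-4,6-dimethyldodeca-2,4-dienoyl]oxy}-4-hydroxyoct-2-en-6-ynedioate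
Product: 28 tert-butyl (2E)-3-[(2S,3S)-3-{[(2E,4E,6S)-4,6-dimethyldodeca-2,4-dienoyl]oxy}-6-oxo-3,6-dihydro-2H-pyran-2-yl]prop-2-enoate, via Z-enoate hydroxy ester 27 (not isolated)
Conditions: H2 (1 atm, 1 equiv uptake), Pd/CaCO3 poisoned with Pb(OAc)2, quinoline, EtOAc, rt; filtration; then PPTS (cat.), toluene, 40 °C
Reagents that add atoms: none
Why: Syn delivery of one equivalent of hydrogen on Pd/CaCO3 poisoned with Pb(OAc)2 (Lindlar semihydrogenation) gives the Z-enoate 27, whose C6 hydroxyl is held next to the methyl ester and closes the six-membered lactone by 6-exo-trig acyl substitution with loss of methanol; conjugated E-alkenes are reduced much more slowly than the alkyne on this catalyst, and with O5 acylated no five-membered lactone can form.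

Step 16
Reactants: 28 tert-butyl (2E)-3-[(2S,3S)-3-{[(2E,4E,6S)-4,6-dimethyldodeca-2,4-dienoyl]oxy}-6-oxo-3,6-dihydro-2H-pyran-2-yl]prop-2-enoate
Product: 29 (2E)-3-[(2S,3S)-3-{[(2E,4E,6S)-4,6-dimethyldodeca-2,4-dienoyl]oxy}-6-oxo-3,6-dihydro-2H-pyran-2-yl]prop-2-enoic acid
Conditions: CF3CO2H/CH2Cl2 (1:4), 0 °C → rt; toluene co-evaporation
Reagents that add atoms: none
Why: Acidolysis of the tert-butyl ester by alkyl–oxygen cleavage, the tert-butyl cation leaving as 2-methylpropene; the lactone and the dienoate cannot ionise in this way, and the absence of base avoids elimination of the C5 carboxylate.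

## Compound list

1 | L-ascorbic acid | C([C@@H]([C@@H]1C(=C(C(=O)O1)O)O)O)O | starting material
2 | L-gulono-1,4-lactone | OC[C@H](O)[C@H]1OC(=O)[C@@H](O)[C@H]1O | intermediate
3 | 5,6-O-isopropylidene-L-gulono-1,4-lactone | CC1(C)OC[C@H](O1)[C@H]2OC(=O)[C@@H](O)[C@H]2O | intermediate
4 | (1R)-1-[(4S)-2,2-dimethyl-1,3-dioxolan-4-yl]-2-oxoethyl oxoacetate (3,4-O-isopropylidene-L-threose 2-glyoxylate) | O=C[C@H](OC(=O)C=O)[C@@H]1COC(C)(C)O1 | intermediate (not isolated)
5 | (2R)-2-[(4S)-2,2-dimethyl-1,3-dioxolan-4-yl]-2-hydroxyacetaldehyde (3,4-O-isopropylidene-L-threose) | O=C[C@H](O)[C@@H]1COC(C)(C)O1 | intermediate (not isolated)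
6 | (4S)-2,2-dimethyl-1,3-dioxolane-4-carbaldehyde | O=C[C@@H]1COC(C)(C)O1 | intermediate
7 | methyl prop-2-ynoate (methyl propiolate) | C#CC(=O)OC | starting material
8 | methyl (4S)-4-[(4S)-2,2-dimethyl-1,3-dioxolan-4-yl]-4-hydroxybut-2-ynoate | COC(=O)C#C[C@H](O)[C@@H]1COC(C)(C)O1 | intermediate
9 | octanoyl chloride | CCCCCCCC(Cl)=O | starting material
10 | (4S)-4-benzyl-1,3-oxazolidin-2-one | O=C1OC[C@H](Cc2ccccc2)N1 | starting material
11 | (4S)-4-benzyl-3-octanoyl-1,3-oxazolidin-2-one | CCCCCCCC(=O)N1[C@@H](Cc2ccccc2)COC1=O | intermediate
12 | (4S)-4-benzyl-3-[(2S)-2-methyloctanoyl]-1,3-oxazolidin-2-one | CCCCCC[C@H](C)C(=O)N1[C@@H](Cc2ccccc2)COC1=O | intermediate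
13 | (2S)-2-methyloctan-1-ol | CCCCCC[C@H](C)CO | intermediate
14 | ethyl 2-(triphenylphosphoranylidene)propanoate | CCOC(=O)C(C)=P(c1ccccc1)(c1ccccc1)c1ccccc1 | starting material
15 | (2S)-2-methyloctanal | CCCCCC[C@H](C)C=O | intermediate (not isolated)
16 | ethyl (2E,4S)-2,4-dimethyldec-2-enoate | CCCCCC[C@H](C)/C=C(C)/C(=O)OCC | intermediate
17 | (2E,4S)-2,4-dimethyldec-2-en-1-ol | CCCCCC[C@H](C)/C=C(C)/CO | intermediate
18 | ethyl (triphenylphosphoranylidene)acetate | CCOC(=O)C=P(c1ccccc1)(c1ccccc1)c1ccccc1 | starting material
19 | (2E,4S)-2,4-dimethyldec-2-enal | CCCCCC[C@H](C)/C=C(C)/C=O | intermediate (not isolated)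
20 | ethyl (2E,4E,6S)-4,6-dimethyldodeca-2,4-dienoate | CCCCCC[C@H](C)/C=C(C)/C=C/C(=O)OCC | intermediate
21 | (2E,4E,6S)-4,6-dimethyldodeca-2,4-dienoic acid | CCCCCC[C@H](C)/C=C(C)/C=C/C(=O)O | intermediate
22 | methyl (4S)-4-[(4S)-2,2-dimethyl-1,3-dioxolan-4-yl]-4-{[(2E,4E,6S)-4,6-dimethyldodeca-2,4-dienoyl]oxy}but-2-ynoate | CCCCCC[C@H](C)/C=C(C)/C=C/C(=O)O[C@@H](C#CC(=O)OC)[C@@H]1COC(C)(C)O1 | intermediate
23 | methyl (4S,5S)-4-{[(2E,4E,6S)-4,6-dimethyldodeca-2,4-dienoyl]oxy}-5,6-dihydroxyhex-2-ynoate | CCCCCC[C@H](C)/C=C(C)/C=C/C(=O)O[C@@H](C#CC(=O)OC)[C@@H](O)CO | intermediate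
24 | tert-butyl (triphenylphosphoranylidene)acetate | CC(C)(C)OC(=O)C=P(c1ccccc1)(c1ccccc1)c1ccccc1 | starting material
25 | methyl (4S,5R)-4-{[(2E,4E,6S)-4,6-dimethyldodeca-2,4-dienoyl]oxy}-5-hydroxy-6-oxohex-2-ynoate (same spatial arrangement as 23; the C5 descriptor changes by CIP ranking only) | CCCCCC[C@H](C)/C=C(C)/C=C/C(=O)O[C@@H](C#CC(=O)OC)[C@@H](O)C=O | intermediate (not isolated)
26 | 1-tert-butyl 8-methyl (2E,4S,5S)-5-{[(2E,4E,6S)-4,6-dimethyldodeca-2,4-dienoyl]oxy}-4-hydroxyoct-2-en-6-ynedioate | CCCCCC[C@H](C)/C=C(C)/C=C/C(=O)O[C@@H](C#CC(=O)OC)[C@@H](O)/C=C/C(=O)OC(C)(C)C | intermediate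
27 | 1-tert-butyl 8-methyl (2E,4S,5S,6Z)-5-{[(2E,4E,6S)-4,6-dimethyldodeca-2,4-dienoyl]oxy}-4-hydroxyocta-2,6-dienedioate | CCCCCC[C@H](C)/C=C(C)/C=C/C(=O)O[C@@H](/C=C\C(=O)OC)[C@@H](O)/C=C/C(=O)OC(C)(C)C | intermediate (not isolated)
28 | tert-butyl (2E)-3-[(2S,3S)-3-{[(2E,4E,6S)-4,6-dimethyldodeca-2,4-dienoyl]oxy}-6-oxo-3,6-dihydro-2H-pyran-2-yl]prop-2-enoate | CCCCCC[C@H](C)/C=C(C)/C=C/C(=O)O[C@H]1C=CC(=O)O[C@H]1/C=C/C(=O)OC(C)(C)C | intermediate
29 | (2E)-3-[(2S,3S)-3-{[(2E,4E,6S)-4,6-dimethyldodeca-2,4-dienoyl]oxy}-6-oxo-3,6-dihydro-2H-pyran-2-yl]prop-2-enoic acid | CCCCCC[C@H](C)/C=C(C)/C=C/C(=O)O[C@H]1C=CC(=O)O[C@H]1/C=C/C(=O)O | target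

## Step count and least certain steps

Total: 16 steps. Longest linear sequence: 12 steps (steps 5–16, from 9 to 29). The carbohydrate branch from 1 is 9 steps (steps 1–4 and 12–16).

Step 4 (key step). What may go wrong: insufficient facial selectivity, either because the ligand does not override the substrate or because the facial sense of the ligand is opposite to the one assumed. Turnover may also be slow if the dioxolane oxygens compete for zinc or if 6 is partly hydrated or oligomerised. Both ligand antipodes are available, so the sense can be settled in the first run. Fallback: abandon the mismatched addition in favour of the matched one followed by an invertive esterification. Setting out from 6 and 7, the antipodal (R,R)-ProPhenol under otherwise identical conditions, now reinforcing the Felkin–Anh preference, should give the anti epimer methyl (4R)-4-[(4S)-2,2-dimethyl-1,3-dioxolan-4-yl]-4-hydroxybut-2-ynoate F1. Mitsunobu esterification of F1 with 21 (PPh3, DIAD, toluene, 0 °C) inverts the carbinol by SN2 displacement of the activated oxygen and comes back to the route at 22. Steps 4 and 12 are thus replaced by two steps.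

Step 14. What may go wrong: loss of the dienoate by β-elimination from the α-hydroxy aldehyde before it is trapped, glycol cleavage of the 1,2-diol by PhI(OAc)2 in competition with the TEMPO-mediated oxidation, acyl migration from O5 to O6 (already possible in step 13, and later opening the way to a butenolide), addition of the ylide to the ynoate, and incomplete E selectivity. Fallback: attach the dienoate last, so that no acyl group sits next to a free hydroxyl or β to an aldehyde. Setting out from 8, the C5 hydroxyl would be capped (TBDPSCl, imidazole, DMF) to give TBDPS ether F2, and aqueous AcOH would then give diol F3. The same TEMPO/PhI(OAc)2 oxidation with in situ olefination by 24 would pass through hydroxy aldehyde F4 to ynoate enoate F5. Semihydrogenation and lactonisation as in step 15 would pass through Z-enoate F6 to silyloxy lactone F7, from which HF·pyridine in THF would free hydroxy lactone F8. Esterification of F8 with 21 (EDC·HCl, DMAP cat., CH2Cl2, 0 °C) comes back to the route at 28. A silyloxy group neither migrates readily nor leaves as an anion. The price is two more steps and a final acylation on a base-sensitive lactone. If glycol cleavage proved to be the dominant loss, the order of events described under step 15 below, in which the secondary hydroxyl is consumed by lactonisation before the oxidation, would be the remedy.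

Step 15. What may go wrong: over-reduction of the Z-enoate or partial reduction of the E-enoate or the dienoate on the palladium surface, and acyl migration to O6 competing with lactonisation. Fallback: reduce first and build the acid arm last. Setting out from 22, the ynoate would be semihydrogenated on the same poisoned catalyst while no free hydroxyl and no alkene other than the dienoate is present, giving Z-enoate acetonide F9. Aqueous AcOH and then PPTS in toluene would remove the acetonide, and the resulting Z-enoate diol F10 would lactonise through its secondary hydroxyl to hydroxymethyl lactone F11. TEMPO/PhI(OAc)2 oxidation to formyl lactone F12 and trapping with 24 in the same flask come back to the route at 28. The weak point of this order is elimination of the C5 carboxylate from the formyl lactone to an aromatic 2-pyranone, which is why it is held in reserve and not used as the main line.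

## Further compounds

F1 | step 4 | methyl (4R)-4-[(4S)-2,2-dimethyl-1,3-dioxolan-4-yl]-4-hydroxybut-2-ynoate | COC(=O)C#C[C@@H](O)[C@@H]1COC(C)(C)O1
F2 | step 14 | methyl (4S)-4-[(tert-butyldiphenylsilyl)oxy]-4-[(4S)-2,2-dimethyl-1,3-dioxolan-4-yl]but-2-ynoate | COC(=O)C#C[C@H](O[Si](c1ccccc1)(c1ccccc1)C(C)(C)C)[C@@H]2COC(C)(C)O2
F3 | step 14 | methyl (4S,5S)-4-[(tert-butyldiphenylsilyl)oxy]-5,6-dihydroxyhex-2-ynoate | COC(=O)C#C[C@H](O[Si](c1ccccc1)(c1ccccc1)C(C)(C)C)[C@@H](O)CO
F4 | step 14 | methyl (4S,5R)-4-[(tert-butyldiphenylsilyl)oxy]-5-hydroxy-6-oxohex-2-ynoate | COC(=O)C#C[C@H](O[Si](c1ccccc1)(c1ccccc1)C(C)(C)C)[C@@H](O)C=O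
F5 | step 14 | 1-tert-butyl 8-methyl (2E,4S,5S)-5-[(tert-butyldiphenylsilyl)oxy]-4-hydroxyoct-2-en-6-ynedioate | COC(=O)C#C[C@H](O[Si](c1ccccc1)(c1ccccc1)C(C)(C)C)[C@@H](O)/C=C/C(=O)OC(C)(C)C
F6 | step 14 | 1-tert-butyl 8-methyl (2E,4S,5S,6Z)-5-[(tert-butyldiphenylsilyl)oxy]-4-hydroxyocta-2,6-dienedioate | COC(=O)/C=C\[C@H](O[Si](c1ccccc1)(c1ccccc1)C(C)(C)C)[C@@H](O)/C=C/C(=O)OC(C)(C)C
F7 | step 14 | tert-butyl (2E)-3-[(2S,3S)-3-[(tert-butyldiphenylsilyl)oxy]-6-oxo-3,6-dihydro-2H-pyran-2-yl]prop-2-enoate | CC(C)(C)[Si](c1ccccc1)(c1ccccc1)O[C@H]2C=CC(=O)O[C@H]2/C=C/C(=O)OC(C)(C)C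
F8 | step 14 | tert-butyl (2E)-3-[(2S,3S)-3-hydroxy-6-oxo-3,6-dihydro-2H-pyran-2-yl]prop-2-enoate | O[C@H]1C=CC(=O)O[C@H]1/C=C/C(=O)OC(C)(C)C
F9 | step 15 | methyl (2Z,4S)-4-[(4S)-2,2-dimethyl-1,3-dioxolan-4-yl]-4-{[(2E,4E,6S)-4,6-dimethyldodeca-2,4-dienoyl]oxy}but-2-enoate | CCCCCC[C@H](C)/C=C(C)/C=C/C(=O)O[C@@H](/C=C\C(=O)OC)[C@@H]1COC(C)(C)O1
F10 | step 15 | methyl (2Z,4S,5S)-4-{[(2E,4E,6S)-4,6-dimethyldodeca-2,4-dienoyl]oxy}-5,6-dihydroxyhex-2-enoate | CCCCCC[C@H](C)/C=C(C)/C=C/C(=O)O[C@@H](/C=C\C(=O)OC)[C@@H](O)CO
F11 | step 15 | (2S,3S)-2-(hydroxymethyl)-6-oxo-3,6-dihydro-2H-pyran-3-yl (2E,4E,6S)-4,6-dimethyldodeca-2,4-dienoate | CCCCCC[C@H](C)/C=C(C)/C=C/C(=O)O[C@H]1C=CC(=O)O[C@H]1CO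
F12 | step 15 | (2R,3S)-2-formyl-6-oxo-3,6-dihydro-2H-pyran-3-yl (2E,4E,6S)-4,6-dimethyldodeca-2,4-dienoate | CCCCCC[C@H](C)/C=C(C)/C=C/C(=O)O[C@H]1C=CC(=O)O[C@H]1C=O
A1 | alternative 1 | tert-butyl (2E,4S)-4-(furan-2-yl)-4-hydroxybut-2-enoate | O[C@H](c1ccco1)/C=C/C(=O)OC(C)(C)C
A2 | alternative 1 | tert-butyl (2E)-3-[(2S)-6-hydroxy-3-oxo-3,6-dihydro-2H-pyran-2-yl]prop-2-enoate (anomeric mixture) | O=C1C=CC(O)O[C@H]1/C=C/C(=O)OC(C)(C)C
A3 | alternative 2 | 3-chloroprop-1-en-1-yl (2E,4E,6S)-4,6-dimethyldodeca-2,4-dienoate (E/Z mixture at the enol ester) | CCCCCC[C@H](C)/C=C(C)/C=C/C(=O)OC=CCCl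
A4 | alternative 2 | tert-butyl (2E)-4-oxobut-2-enoate | O=C/C=C/C(=O)OC(C)(C)C
A5 | alternative 2 | tert-butyl (2E,4S,5S)-5-{[(2E,4E,6S)-4,6-dimethyldodeca-2,4-dienoyl]oxy}-4-hydroxyhepta-2,6-dienoate | CCCCCC[C@H](C)/C=C(C)/C=C/C(=O)O[C@@H](C=C)[C@@H](O)/C=C/C(=O)OC(C)(C)C
A6 | alternative 3 | (3S,4S)-hexa-1,5-diene-3,4-diol | C=C[C@H](O)[C@@H](O)C=C
A7 | alternative 3 | (3S,4S)-4-(prop-2-enoyloxy)hexa-1,5-dien-3-yl (2E,4E,6S)-4,6-dimethyldodeca-2,4-dienoate | CCCCCC[C@H](C)/C=C(C)/C=C/C(=O)O[C@@H](C=C)[C@@H](OC(=O)C=C)C=C
A8 | alternative 3 | tert-butyl prop-2-enoate | C=CC(=O)OC(C)(C)C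
A9 | alternative 3 | tert-butyl (2E)-3-[(2S,3S)-3-{[(2E,4E,6S)-4,6-dimethyldodeca-2,4-dienoyl]oxy}-6-oxo-3,6-dihydro-2H-pyran-2-yl]prop-2-enoate (identical with 28) | CCCCCC[C@H](C)/C=C(C)/C=C/C(=O)O[C@H]1C=CC(=O)O[C@H]1/C=C/C(=O)OC(C)(C)C
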